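**Strategy.** The seven-membered ring is grown from a five-membered one. C6 and C10, the two ring carbons flanking the C1–C5 fusion bond, both carry oxygen in the target, so they are treated as the carbonyls left when a cyclobutane-1,2-diol is cleaved. One enantioselective enone–alkene (2+2) photocycloaddition joins 3-methylcyclopentenone to a symmetric 1,2-bis(silyloxy)cyclopentene. It forms C1–C10 and C5–C6, the quaternary C1 and a 5-4-5 tricycle whose C6–C10 bond is later cut to give the hydroazulene. The alkene carries the C8 carbonyl as a twofold-symmetric (2R,3R)-butanediol ketal, so neither regio- nor alkene-face isomers can form and only the enone face needs control.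

Key step: step 3

Remark on locants and faces: C1 is the methyl-bearing fusion carbon, C2 and C3 the cyclopentane CH2 groups, C4 the isopropyl carbinol carbon, C5 the fusion CH, C6 the ester carbon, C7 the CH2, C8 the epoxide ring carbon (C14 its CH2), C9 and C10 the diol carbons (C10 bonded to C1); β is the face of the C1 methyl group, α the opposite face; in these locants the target is 1S,4R,5S,6S,8S,9S,10S.

Remark on design: the C4 carbonyl is masked before the silyl ethers are removed, because a free C6 cyclobutanol next to a C4 ketone would open by retro-aldol cleavage of C5–C6, and a C4/C6 β-diketone after ring cleavage could not take up an isopropyl nucleophile. The C4 ketal is the fast-hydrolysing 1,3-dioxane and the C8 ketal the slow (4R,5R)-4,5-dimethyl-1,3-dioxolane, so C4 can be freed first.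

Step 1
Reactants: 1 dimethyl 3-oxopentanedioate; 2 (2R,3R)-butane-2,3-diol
Product: 3 dimethyl 2,2'-[(4R,5R)-4,5-dimethyl-1,3-dioxolane-2,2-diyl]diacetate
Conditions: TsOH·H2O (cat.), toluene, reflux, Dean–Stark
Reagents that add atoms: none
Why: Acid-catalysed ketalisation with azeotropic removal of water masks the future C8 carbonyl; the twofold-symmetric diol creates no new stereocentre.

Step 2
Reactants: 3 dimethyl 2,2'-[(4R,5R)-4,5-dimethyl-1,3-dioxolane-2,2-diyl]diacetate
Product: 4 (2R,3R)-2,3-dimethyl-7,8-bis(trimethylsilyloxy)-1,4-dioxaspiro[4.4]non-7-ene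
Conditions: Na, Me3SiCl, toluene, reflux
Reagents that add atoms: chlorotrimethylsilane, C[Si](C)(C)Cl
Why: Rühlmann acyloin condensation: sodium reduces both ester groups, the five-membered enediolate closes and is trapped as the bis(silyl) enediol ether, as is standard for glutarates.

Step 3
Reactants: 5 3-methylcyclopent-2-en-1-one; 4 (2R,3R)-2,3-dimethyl-7,8-bis(trimethylsilyloxy)-1,4-dioxaspiro[4.4]non-7-ene
Product: 6 cis-anti-cis 5-4-5 tricyclic ketone (C4 ketone; 1β-methyl; 5β-H; 6α- and 10α-OSiMe3; C8 dimethyldioxolane ketal)
Conditions: hν (366 nm), chiral oxazaborolidine from α,α-bis(3,5-dimethylphenyl)prolinol and 2,4,6-trifluorophenylboronic acid (50 mol%), AlBr3 (50 mol%), 4 (3 equiv, excess recovered), CH2Cl2, −75 °C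
Reagents that add atoms: none
Why: Proposed new method: the AlBr3-activated oxazaborolidine binds the C4 carbonyl of 5 and shifts its absorption to longer wavelength so that only the bound enone is excited at 366 nm, and after intersystem crossing the triplet enone adds stepwise to the electron-rich C6=C10 bond of 4 through a 1,4-diradical that collapses to the cyclobutane (bonds C1–C10 and C5–C6); the closest known reaction types are the oxazaborolidine–AlBr3-catalysed enantioselective intermolecular (2+2) photocycloaddition of cyclic enones to simple alkenes and the uncatalysed addition of cyclopentenones to 1,2-bis(trimethylsilyloxy)cycloalkenes. The four-membered ring closes by recombination of the diradical, and ring strain allows only cis fusion to each five-membered ring. C1 is set by the catalyst, whose aryl group shields one face of the bound enone (the prolinol antipode that exposes the required face is fixed in the first runs); C5 follows as cis to the C1 methyl, and C6 and C10 are cis through the ring of 4 and should lie anti to the cyclopentanone because the alkene approaches with its ring turned away. The step needs enantiofacial control only, since the two alkene carbons and, through the twofold axis of the ketal, the two alkene faces are equivalent. A dark Mukaiyama–Michael addition should be slow at the fully substituted β-carbon of 5 and is checked by a run without light.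

Step 4
Reactants: 6 cis-anti-cis tricyclic ketone
Product: 8 tricyclic 6α/10α-diol bearing the C4 1,3-dioxane ketal and the C8 dimethyldioxolane ketal, via bis-silyl dioxane ketal 7 (not isolated)
Conditions: Me3SiO(CH2)3OSiMe3, Me3SiOTf (5 mol%), CH2Cl2, −78 → −30 °C; Et3N; then K2CO3 (cat.), MeOH, rt
Reagents that add atoms: 1,3-bis(trimethylsilyloxy)propane, C[Si](C)(C)OCCCO[Si](C)(C)C
Why: Noyori ketalisation under aprotic conditions masks the C4 carbonyl while the silyl ethers are still in place, after which methanolysis frees the cis-diol; no stereocentre changes.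

Step 5
Reactants: 8 tricyclic 6α/10α-diol bis-ketal
Product: 10 trans-fused (5α-H) hydroazulene-6/10-dione bis-ketal, via cis-fused dione 9 (not isolated)
Conditions: Pb(OAc)4, CH2Cl2, −20 °C; filtration; then DBU, CH2Cl2, rt
Reagents that add atoms: none
Why: Criegee glycol cleavage of the strained cis-cyclobutane-1,2-diol breaks C6–C10 and releases the C6 and C10 carbonyls of the seven-membered ring, and base equilibration through the C5 enolate of the C6 ketone should convert the cis fusion into the trans one, expected to be the more stable for a hydroazulenone with the carbonyl in the seven-membered ring (cyclic β-keto ketals re-close if opened).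

Step 6
Reactants: 10 trans-fused 6/10-dione bis-ketal
Product: 11 trans-fused 6/10-diol bis-ketal (carbinol epimers)
Conditions: LiAlH4, THF, 0 → 40 °C
Reagents that add atoms: none
Why: Hydride reduction turns both ketones into carbinols so that neither is attacked or enolised during the isopropyl addition; the configuration at C6 and C10 is irrelevant because both are oxidised again in step 9.

Step 7
Reactants: 11 trans-fused 6/10-diol bis-ketal
Product: 12 trans-fused 6/10-dihydroxy-4-ketone with the C8 ketal retained
Conditions: PPTS (cat.), THF/H2O (4:1), 40 °C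
Reagents that add atoms: water, O
Why: Acid-catalysed ketal hydrolysis, selective because a ketone 1,3-dioxane is cleaved much faster than a 1,3-dioxolane and the C8 ketal is further slowed by its two ring methyl groups and two β-hydroxyl groups; 12 is used at once, without contact with base, to keep C5 intact.

Step 8
Reactants: 12 trans-fused 6/10-dihydroxy-4-ketone
Product: 13 4β-hydroxy-4α-isopropyl-6/10-diol (carbinol epimers at C6 and C10)
Conditions: i-PrMgCl (excess), CeCl3, THF, −78 → 0 °C
Reagents that add atoms: isopropylmagnesium chloride, CC(C)[Mg]Cl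
Why: Organocerium (Imamoto-type) addition to a hindered, enolisable cyclopentanone; the reagent should attack C4 from the α face, away from the axial C1 methyl that sits 1,3 to C4 on the β face of the trans-fused bicycle, giving the 4β-hydroxy-4α-isopropyl centre.

Step 9
Reactants: 13 4β-hydroxy-4α-isopropyl-6/10-diol
Product: 14 4β-hydroxy-4α-isopropyl-6/10-dione
Conditions: Dess–Martin periodinane, pyridine, CH2Cl2, 0 °C → rt
Reagents that add atoms: none
Why: Dess–Martin oxidation of the two secondary carbinols under buffered, non-basic conditions regenerates the C6 and C10 ketones without retro-aldol loss of the tertiary β-hydroxy ketone.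

Step 10
Reactants: 14 4β-hydroxy-4α-isopropyl-6/10-dione
Product: 15 4β/6α-dihydroxy-4α-isopropyl-10-ketone
Conditions: Me4NBH(OAc)3, MeCN/AcOH (1:1), −30 °C
Reagents that add atoms: none
Why: Evans–Saksena reduction: the tertiary C4 hydroxyl binds boron and delivers hydride intramolecularly to the β face of the C6 carbonyl, giving the anti-1,3-diol (6α-OH), while the C10 ketone, which has no β-hydroxyl, should stay untouched.

Step 11
Reactants: 15 4β/6α-dihydroxy-10-ketone
Product: 17 6α-isovalerate with 4β-trimethylsilyloxy group and C10 ketone, via hydroxy ester 16 (not isolated)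
Conditions: isovaleric anhydride, DMAP (cat.), Et3N, CH2Cl2, rt; then N-(trimethylsilyl)imidazole, 40 °C
Reagents that add atoms: isovaleric anhydride, CC(C)CC(=O)OC(=O)CC(C)C; N-(trimethylsilyl)imidazole, C[Si](C)(C)n1ccnc1
Why: DMAP-catalysed acylation takes the only secondary hydroxyl (C6) and leaves the hindered tertiary C4 hydroxyl, which is then silylated in the same flask so that no alkoxide sits next to the ester in the following base step.

Step 12
Reactants: 17 6α-isovalerate 4β-silyl ether 10-ketone
Product: 18 C9=C10 enol triflate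
Conditions: KN(SiMe3)2 (1.1 equiv), THF, −78 °C; PhNTf2, −78 → 0 °C
Reagents that add atoms: N-phenylbis(trifluoromethanesulfonimide), O=S(=O)(N(c1ccccc1)S(=O)(=O)C(F)(F)F)C(F)(F)F
Why: Kinetic enolate formation and O-triflation; the C10 ketone can enolise only towards C9 because C1 is quaternary, and it is deprotonated faster than the ester.

Step 13
Reactants: 18 C9=C10 enol triflate
Product: 19 C9=C10 alkene (6α-isovalerate; 4β-OSiMe3; C8 ketal)
Conditions: Pd(OAc)2 (5 mol%), PPh3, HCO2H, n-Bu3N, DMF, 60 °C
Reagents that add atoms: none
Why: Palladium-catalysed formate reduction of the enol triflate (oxidative addition, hydride transfer from formate, reductive elimination) gives the disubstituted alkene.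

Step 14
Reactants: 19 C9=C10 alkene
Product: 20 C8 enone (8-oxo; C9=C10; 6α-isovalerate; 4β-hydroxy-4α-isopropyl)
Conditions: 1 M HCl, THF, 0 °C → rt
Reagents that add atoms: water, O
Why: Acid hydrolysis of the now allylic, hence activated, C8 ketal releases the conjugated enone, and the tertiary silyl ether is cleaved at the same time.

Step 15
Reactants: 20 C8 enone
Product: 21 9α/10α-dihydroxy-8-ketone
Conditions: OsO4 (5 mol%), NMO, citric acid, t-BuOH/H2O, rt
Reagents that add atoms: osmium tetroxide (catalytic oxygen carrier), O=[Os](=O)(=O)=O; N-methylmorpholine N-oxide, C[N+]1([O-])CCOCC1; water, O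
Why: Catalytic osmylation under Upjohn conditions with an acid additive for an electron-poor alkene adds both hydroxyls suprafacially from the α face, opposite the C1 methyl on the neighbouring quaternary carbon, setting 9α-OH and 10α-OH.

Step 16
Reactants: 21 9α/10α-dihydroxy-8-ketone
Product: 22 9α/10α-acetonide 8-ketone
Conditions: Me2C(OMe)2, PPTS (cat.), acetone, rt
Reagents that add atoms: 2,2-dimethoxypropane, COC(C)(C)OC
Why: Acetonide formation on the cis-diol protects the α,β-dihydroxy ketone against retro-aldol and α-ketol pathways and keeps free hydroxyls out of the methylenation.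

Step 17
Reactants: 22 9α/10α-acetonide 8-ketone
Product: 23 8-methylene 9α/10α-acetonide
Conditions: Zn, CH2Br2, TiCl4, THF/CH2Cl2, 0 °C → rt
Reagents that add atoms: dibromomethane, BrCBr
Why: Lombardo–Takai methylenation, a non-basic zinc–titanium methylene reagent that converts ketones but not esters and should neither epimerise the α-oxygenated C9 nor eliminate the β-acyloxy group at C6.

Step 18
Reactants: 23 8-methylene 9α/10α-acetonide
Product: 24 8-methylene-4β/9α/10α-triol 6α-isovalerate
Conditions: AcOH/H2O (4:1), 40 °C
Reagents that add atoms: none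
Why: Mild acid hydrolysis of the acetonide frees the C9 and C10 hydroxyls before the acid-sensitive epoxide exists.

Step 19
Reactants: 24 8-methylene-4β/9α/10α-triol 6α-isovalerate
Product: 25 CNP0307265.1
Conditions: VO(acac)2 (5 mol%), t-BuOOH, CH2Cl2, 0 °C → rt
Reagents that add atoms: tert-butyl hydroperoxide, CC(C)(C)OO
Why: Vanadium-catalysed hydroxyl-directed epoxidation: the allylic 9α-hydroxyl binds vanadium and delivers the peroxide oxygen to the α face of the exocyclic alkene, placing the epoxide oxygen cis to C9–OH as in the target.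

**Compound list**

1 | dimethyl 3-oxopentanedioate | COC(=O)CC(=O)CC(=O)OC | starting material
2 | (2R,3R)-butane-2,3-diol | C[C@@H](O)[C@@H](C)O | starting material
3 | dimethyl 2,2'-[(4R,5R)-4,5-dimethyl-1,3-dioxolane-2,2-diyl]diacetate | COC(=O)CC1(CC(=O)OC)O[C@H](C)[C@@H](C)O1 | intermediate
4 | (2R,3R)-2,3-dimethyl-7,8-bis(trimethylsilyloxy)-1,4-dioxaspiro[4.4]non-7-ene | C[Si](C)(C)OC1=C(O[Si](C)(C)C)CC2(C1)O[C@H](C)[C@@H](C)O2 | intermediate
5 | 3-methylcyclopent-2-en-1-one | CC1=CC(=O)CC1 | starting material
6 | cis-anti-cis 5-4-5 tricyclic ketone: C4 ketone, 1β-methyl, 5β-H, 6α- and 10α-trimethylsilyloxy, C8 spiro (4R,5R)-4,5-dimethyl-1,3-dioxolane | O=C1CC[C@@]2(C)[C@@H]1[C@]3(O[Si](C)(C)C)CC4(O[C@H](C)[C@@H](C)O4)C[C@]23O[Si](C)(C)C | intermediate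
7 | 6 with the C4 carbonyl as spiro 1,3-dioxane (bis-silyl ether) | C12(OCCCO1)CC[C@@]3(C)[C@@H]2[C@]4(O[Si](C)(C)C)CC5(O[C@H](C)[C@@H](C)O5)C[C@]34O[Si](C)(C)C | intermediate (not isolated)
8 | tricyclic 6α,10α-diol with C4 spiro 1,3-dioxane and C8 spiro (4R,5R)-4,5-dimethyl-1,3-dioxolane | C12(OCCCO1)CC[C@@]3(C)[C@@H]2[C@]4(O)CC5(O[C@H](C)[C@@H](C)O5)C[C@]34O | intermediate
9 | cis-fused (5β-H) 1β-methylbicyclo[5.3.0]decane-6,10-dione with C4 dioxane and C8 dimethyldioxolane ketals | O=C1CC2(O[C@H](C)[C@@H](C)O2)CC(=O)[C@@]2(C)CCC3(OCCCO3)[C@@H]12 | intermediate (not isolated)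
10 | trans-fused (5α-H) 1β-methylbicyclo[5.3.0]decane-6,10-dione with C4 dioxane and C8 dimethyldioxolane ketals | O=C1CC2(O[C@H](C)[C@@H](C)O2)CC(=O)[C@@]2(C)CCC3(OCCCO3)[C@H]12 | intermediate
11 | trans-fused 6,10-diol of 10, C6 and C10 configuration not controlled | OC1CC2(O[C@H](C)[C@@H](C)O2)CC(O)[C@@]2(C)CCC3(OCCCO3)[C@H]12 | intermediate
12 | trans-fused 6,10-dihydroxy-4-ketone with C8 dimethyldioxolane ketal, C6 and C10 configuration not controlled | OC1CC2(O[C@H](C)[C@@H](C)O2)CC(O)[C@@]2(C)CCC(=O)[C@H]12 | intermediate
13 | 4β-hydroxy-4α-isopropyl-6,10-diol with C8 ketal, C6 and C10 configuration not controlled | OC1CC2(O[C@H](C)[C@@H](C)O2)CC(O)[C@@]2(C)CC[C@@](O)(C(C)C)[C@H]12 | intermediate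
14 | 4β-hydroxy-4α-isopropyl-6,10-dione with C8 ketal | O=C1CC2(O[C@H](C)[C@@H](C)O2)CC(=O)[C@@]2(C)CC[C@@](O)(C(C)C)[C@H]12 | intermediate
15 | 4β,6α-dihydroxy-4α-isopropyl-10-ketone with C8 ketal | O[C@H]1CC2(O[C@H](C)[C@@H](C)O2)CC(=O)[C@@]2(C)CC[C@@](O)(C(C)C)[C@H]12 | intermediate
16 | 6α-(3-methylbutanoyloxy)-4β-hydroxy-10-ketone with C8 ketal | CC(C)CC(=O)O[C@H]1CC2(O[C@H](C)[C@@H](C)O2)CC(=O)[C@@]2(C)CC[C@@](O)(C(C)C)[C@H]12 | intermediate (not isolated)
17 | 6α-(3-methylbutanoyloxy)-4β-trimethylsilyloxy-10-ketone with C8 ketal | CC(C)CC(=O)O[C@H]1CC2(O[C@H](C)[C@@H](C)O2)CC(=O)[C@@]2(C)CC[C@@](O[Si](C)(C)C)(C(C)C)[C@H]12 | intermediate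
18 | C9=C10 enol triflate of 17 (triflate on C10) | CC(C)CC(=O)O[C@H]1CC2(O[C@H](C)[C@@H](C)O2)C=C(OS(=O)(=O)C(F)(F)F)[C@@]2(C)CC[C@@](O[Si](C)(C)C)(C(C)C)[C@H]12 | intermediate
19 | C9=C10 alkene with 6α-isovalerate, 4β-trimethylsilyloxy and C8 ketal | CC(C)CC(=O)O[C@H]1CC2(O[C@H](C)[C@@H](C)O2)C=C[C@@]2(C)CC[C@@](O[Si](C)(C)C)(C(C)C)[C@H]12 | intermediate
20 | 8-oxo-C9=C10 enone with 6α-isovalerate and 4β-hydroxy-4α-isopropyl | CC(C)CC(=O)O[C@H]1CC(=O)C=C[C@@]2(C)CC[C@@](O)(C(C)C)[C@H]12 | intermediate
21 | 4β,9α,10α-trihydroxy-8-ketone 6α-isovalerate | CC(C)CC(=O)O[C@H]1CC(=O)[C@@H](O)[C@@H](O)[C@@]2(C)CC[C@@](O)(C(C)C)[C@H]12 | intermediate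
22 | 9α,10α-O-isopropylidene-4β-hydroxy-8-ketone 6α-isovalerate | CC(C)CC(=O)O[C@H]1CC(=O)[C@@H](OC3(C)C)[C@@H](O3)[C@@]2(C)CC[C@@](O)(C(C)C)[C@H]12 | intermediate
23 | 8-methylene-9α,10α-O-isopropylidene-4β-ol 6α-isovalerate | CC(C)CC(=O)O[C@H]1CC(=C)[C@@H](OC3(C)C)[C@@H](O3)[C@@]2(C)CC[C@@](O)(C(C)C)[C@H]12 | intermediate
24 | 8-methylene-4β,9α,10α-triol 6α-isovalerate | CC(C)CC(=O)O[C@H]1CC(=C)[C@@H](O)[C@@H](O)[C@@]2(C)CC[C@@](O)(C(C)C)[C@H]12 | intermediate
25 | CNP0307265.1: 8,14-epoxy-4β,9α,10α-trihydroxy-4α-isopropyl-1β-methyl trans-hydroazulen-6α-yl 3-methylbutanoate, epoxide oxygen α | CC(C)CC(=O)O[C@H]1C[C@]2(CO2)[C@@H](O)[C@@H](O)[C@@]2(C)CC[C@@](O)(C(C)C)[C@H]12 | target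

**Totals.** 19 steps. Longest linear sequence: 19 steps (1 → 25); enone 5 is purchased and enters at step 3.

**Steps most likely to fail**

1. Step 3 (proposed new method). The catalyst may shield the faces of a five-membered, β-substituted enone too weakly. The Lewis acid may also consume the silyl enol ether in the dark by conjugate addition or silyl transfer, or open the donor–acceptor cyclobutane of the product. Fallback with known chemistry: setting out from 5 and 4, direct irradiation (about 350 nm, Pyrex, CH2Cl2, −20 °C, no Lewis acid) is the established addition of cyclopentenones to 1,2-bis(trimethylsilyloxy)cycloalkenes. It should give 6 together with the mirror-core cycloadduct F1. Because the (R,R)-ketal is a fixed stereo-element, the two are diastereomers and are separated by chromatography (preparative HPLC if needed). The route is rejoined at 6.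

2. Step 8. The branched Grignard reagent may reduce the hindered cyclopentanone by β-hydride transfer or enolise it instead of adding. Fallback: setting out from 12, CH2=C(CH3)MgBr/CeCl3 (no β-hydrogen to transfer, less basic) should give the isopropenyl carbinol F2, which is hydrogenated (H2, PtO2, EtOAc) to return to the route at 13. An attack from the β face would remain a risk in both variants.

3. Step 7. The rate difference between the two ketals may be too small, so that the C8 ketal is lost together with the C4 dioxane. Fallback: setting out from 11, both ketals are hydrolysed on purpose (1 M HCl, THF) to the diketo diol F3. The unhindered C8 carbonyl, flanked by two CH2 groups, is then re-ketalised selectively with diol 2 (PPTS, benzene, Dean–Stark) beside the neopentyl-like C4 ketone. This returns to the route at 12.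

**Further compounds**

F1 | step 3 | diastereomer of 6 with the mirror-image tricyclic core and the same (4R,5R)-ketal | O=C1CC[C@]2(C)[C@H]1[C@@]3(O[Si](C)(C)C)CC4(O[C@H](C)[C@@H](C)O4)C[C@@]23O[Si](C)(C)C
F2 | step 8 | 4β-hydroxy-4α-isopropenyl-6,10-diol with C8 ketal, C6 and C10 configuration not controlled | OC1CC2(O[C@H](C)[C@@H](C)O2)CC(O)[C@@]2(C)CC[C@@](O)(C(C)=C)[C@H]12
F3 | step 7 | trans-fused 6,10-dihydroxy-4,8-dione, C6 and C10 configuration not controlled | OC1CC(=O)CC(O)[C@@]2(C)CCC(=O)[C@H]12
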